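(The readings stem from a simulated flask for substances that don't exist, noise included.)

The pitfall with these flasks is to carry a percentage from one run to another when the initiator charge differs, as it does between cedar and birch. So we count turnovers instead, dividing the monomer in chains at a reading by the initiator charged.

| flask | free monomer | transfer agent | protic impurity | initiator | remark | time |
|---|---|---|---|---|---|---|
| Thursday's | 0.50 M | 0.15 M | 0.14 M | 3.4 mM | run made earlier |  |
| Saturday's | 0.50 M | 0.15 M | 0.20 M | 3.4 mM | run made earlier |  |
| Monday's | 0.50 M | 0.15 M | 0.29 M | 3.4 mM | run made earlier |  |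
| Tuesday's | 0.50 M | 0.15 M | 0.15 M | 4 mM | run made earlier |  |
| cedar | 0.50 M | 0.150 M | 0.250 M | 5.0 mM |  | 2.5 h |
| birch | 0.50 M | 0.150 M | 0.150 M | 3.4 mM |  | 4.0 h |

1. the winner by amount of monomer in chains, in percent of the free monomer charged; "neither" if no more than 2 percentage points parts them (cedar / birch / neither)
2. how much monomer in chains is there at the end, in percent of the free monomer charged: cedar
3. how much monomer in chains is there at the end, in percent of the free monomer charged: birch

- Thursday's (time / h: monomer in chains / %): 0.250: 1.2; 0.667: 5.1; 1.33: 12.0; 2.00: 17.8; 3.00: 23.7
- Saturday's (time / h: monomer in chains / %): 0.250: 1.4; 0.417: 2.5; 0.833: 7.0; 1.33: 11.6; 3.00: 23.2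
- Monday's (time / h: monomer in chains / %): 0.500: 3.1; 1.00: 8.6; 1.50: 12.9; 2.50: 19.7; 3.00: 21.7
- Tuesday's (time / h: monomer in chains / %): 0.250: 1.2; 0.667: 5.6; 1.33: 14.4; 2.00: 20.8; 3.00: 27.7

(readings scatter by 0.3 percentage points)

- reactions considered so far: living end + transfer agent -> dead chain; protic impurity + free monomer -> quenched substrate; free monomer + initiator -> living end + monomer in chains; free monomer + living end -> monomer in chains + living end

Reading the rows at 3.00 h, Thursday's run gives a count of 34.9, and Tuesday's, with more initiator and nearly the same protic impurity, gives 34.6, so the count carried across that change of initiator. Saturday's gives 34.1 and Monday's 31.9, so at one initiator charge Monday's count, with the most protic impurity of these runs, reads lower than Thursday's.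

Monday's count at cedar's own time of 2.5 h, taken along the line between its rows at 1.50 h and 2.50 h, is 29.0, which we take for cedar, whose protic impurity of 0.250 M lies near Monday's, and cedar should then reach 29.0%. For birch we go back to Thursday's counts, which gained 12.7 h⁻¹ and then 8.68 h⁻¹. If the hourly gain shrinks by that ratio once more, birch's turnover count, the monomer in chains per initiator charged, reaches 40.8 at 4.0 h, which is 27.7%. Our gap of 1.2 percentage points is less than the margin of 2 points, so we say neither.

The forecast also says neither, with cedar at 28% and birch at 27.4%, on the ground that “Tuesday's run shows yield scales nearly linearly with initiator”. Our cedar figure stands higher than the forecast's.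

The flasks give neither: cedar 27.7%, birch 27.2%.

    living end + transfer agent → dead chain (kL = 0.0538 M⁻¹ min⁻¹)
    protic impurity + free monomer → quenched substrate (k = 0.00944 M⁻¹ min⁻¹)
    free monomer + initiator → living end + monomer in chains (k = 0.0571 M⁻¹ min⁻¹)
    free monomer + living end → monomer in chains + living end, rate k4*[living end]*[free monomer] (k = 1.06 M⁻¹ min⁻¹)

Cedar's count came to 27.7 against the 29.0 taken from Monday's, and birch's to 40.0 against 40.8. In birch at 2.00 h, with 5.50% of the initiator left and living end at 0.00162 M, the making of monomer in chains had behind it 66% of its turnover up to 4.00 h, and by that time the living end stood at 7.12 × 10⁻⁴ M while quenched substrate had reached 16.9% of the free monomer charged. For the same flask as birch with 0.0058 M of initiator our count gives 47.3%, but that flask gave 41.2%, a count of 35.5, with 43% of its free monomer left.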